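**Strategy.** The plan removes the two chelated phenol oxygens last in the retrosynthesis. C5–OH on ring A and C5''–OH on ring D lie ortho to the C4 and C4'' ketones. These are the only C–H sites the carbonyls can reach, because C8a and C8a'' carry the pyranone oxygens. One ketone-directed, palladium-catalysed C–H oxygenation forms both C–O bonds at the end. Its precursor is the (2S,2''S)-5,5''-dideoxy biflavanone with ring E as its acetate. Rings A and D are then plain paeonol-type rings, so the C6''/C8'' ambiguity disappears. The precursor is built from chromones: two rhodium-catalysed asymmetric 1,4-additions of arylboronic acids set C2 and C2'', and one Suzuki–Miyaura coupling makes C3'–C6''.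

Key step: step 8

Numbering: flavanone numbering is used. Unit 1 has rings A (C5–C8), C (O1–C4) and B (primed atoms). Unit 2 has rings D and F (doubly primed atoms) and ring E (triply primed atoms).

Assumption: the C3'–C6'' axis is drawn without a descriptor and carries only OH, OMe, OMe and H in its ortho positions, so it is treated as not configurationally fixed.

Assumption: the (S)-bisphosphine is assigned to the (2S) series by the quadrant model that holds for cyclic enones. A calibration run on the first addition would confirm the sense, and the antipodal ligand is equally accessible.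

Design remark: both C2 centres are set by aryl transfer to chromones, not by closing 2'-hydroxychalcones. That closure is reversible and poorly enantioselective without an extra activating group. The strongly basic aldol steps it requires would also destroy an aryl acetate and would let an acetyl/formyl biaryl condense with itself.

Ligand: (S)-MeO-F12-BIPHEP is (S)-6,6'-dimethoxy-2,2'-bis[bis(3,4,5-trifluorophenyl)phosphino]-1,1'-biphenyl.

Step 1
Reactants: 1 paeonol (2'-hydroxy-4'-methoxyacetophenone)
Product: 3 7-methoxy-4H-chromen-4-one (7-methoxychromone), via enaminone 2 (not isolated)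
Conditions: Me2NCH(OMe)2 (2 equiv), toluene, 100 °C; concentrate; conc. HCl, CH2Cl2, 40 °C
Reagents that add atoms: N,N-dimethylformamide dimethyl acetal COC(OC)N(C)C
Why: Enaminone route to chromones: the formamide acetal condenses with the acetyl CH3, and acid then lets the chelated phenol add to the enaminone β-carbon and expel dimethylamine, a standard closure for 2,3-unsubstituted chromones that needs no phenol protection.

Step 2
Reactants: 3 7-methoxychromone; 4 (3-bromo-4-methoxyphenyl)boronic acid
Product: 5 (2S)-2-(3-bromo-4-methoxyphenyl)-7-methoxychroman-4-one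
Conditions: [Rh(C2H4)2Cl]2 (1.5 mol %), (S)-MeO-F12-BIPHEP (3.3 mol %) and aq KOH (3 mol %) premixed, then 3, 4 (2 equiv), CH2Cl2–H2O 10:1, 20 °C
Reagents that add atoms: none
Why: Hayashi–Miyaura asymmetric 1,4-addition: the aryl–rhodium species held by the electron-poor C2-symmetric bisphosphine inserts the chromone C2=C3 bond on the face left open by the ligand quadrants and thereby sets C2 as (S), hydrolysis of the oxa-π-allyl rhodium occurs in a nearly neutral medium in which the flavanone does not ring-open, dichloromethane tempers the catalyst so that 1,2-addition to the new ketone is suppressed, and the aryl bromide is inert to monovalent rhodium at 20 °C.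

Step 3
Reactants: 1 paeonol
Product: 6 1-(5-bromo-2-hydroxy-4-methoxyphenyl)ethanone (5'-bromopaeonol)
Conditions: NBS (1.05 equiv), MeCN, 0 to 20 °C
Reagents that add atoms: N-bromosuccinimide O=C1CCC(=O)N1Br
Why: Electrophilic aromatic bromination is steered to C5', para to the phenol and ortho to the methoxy group, because C3' is crowded between two oxygens and C6' is meta to both donors and ortho to the acetyl group; this carbon becomes C6'' of ring D.

Step 4
Reactants: 6 5'-bromopaeonol
Product: 8 6-bromo-7-methoxy-4H-chromen-4-one, via bromo enaminone 7 (not isolated)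
Conditions: Me2NCH(OMe)2 (2 equiv), toluene, 100 °C; concentrate; conc. HCl, CH2Cl2, 40 °C
Reagents that add atoms: N,N-dimethylformamide dimethyl acetal COC(OC)N(C)C
Why: Same enaminone route to chromones as in step 1, with the aryl bromide as a spectator.

Step 5
Reactants: 8 6-bromo-7-methoxychromone
Product: 9 7-methoxy-6-(4,4,5,5-tetramethyl-1,3,2-dioxaborolan-2-yl)-4H-chromen-4-one
Conditions: B2pin2 (1.2 equiv), Pd(dppf)Cl2 (3 mol %), KOAc (3 equiv), 1,4-dioxane, 90 °C
Reagents that add atoms: bis(pinacolato)diboron CC1(C)OB(OC1(C)C)B1OC(C)(C)C(C)(C)O1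
Why: Miyaura borylation of an aryl bromide, with acetate as a base too weak to open the chromone; boron is placed on this achiral partner so that flavanone 5 never has to be borylated under heat and base.

Step 6
Reactants: 5 (2S)-3'-bromo-4',7-dimethoxyflavanone; 9 chromone 6-boronate
Product: 10 (2S)-7-methoxy-2-[4-methoxy-3-(7-methoxy-4-oxo-4H-chromen-6-yl)phenyl]chroman-4-one
Conditions: Pd2(dba)3 (1.5 mol %), SPhos (6 mol %), 9 (1.2 equiv), 0.5 M aq K3PO4 (2 equiv), THF, 40 °C; work-up with pH 5 buffer
Reagents that add atoms: none
Why: Suzuki–Miyaura coupling with a dialkylbiarylphosphine ligand made for ortho-oxygenated biaryls, fast enough at 40 °C that the phosphate, which stays largely in the aqueous layer, should not enolise C3 and trigger the retro-oxa-Michael opening that alone could erode C2, while the weakly acidic work-up re-closes any chromone opened by hydroxide.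

Step 7
Reactants: 10 flavanone–chromone biaryl; 11 (4-acetoxyphenyl)boronic acid
Product: 12 (2S,2''S)-5,5''-dideoxy biflavanone with 7-OMe, 4'-OMe, 7''-OMe, ring E 4'''-acetate and the C3'–C6'' biaryl bond
Conditions: [Rh(C2H4)2Cl]2 (2.5 mol %), (S)-MeO-F12-BIPHEP (5.5 mol %) and aq KOH (5 mol %) premixed, then 10, 11 (3 equiv), CH2Cl2–H2O 10:1, 20 °C
Reagents that add atoms: none
Why: Second Hayashi–Miyaura asymmetric 1,4-addition, in which the same ligand enantiomer overrides the remote C2 centre and sets C2'' as (S), the 6''-aryl group lies far from the reacting C2''=C3'' bond, the ketone of unit 1 is spared for the same reason as in step 2, and ring E arrives already acetylated so that no strongly basic aldol step and no base-mediated acylation of an epimerisable 4'''-hydroxyflavanone is ever needed.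

Step 8
Reactants: 12 (2S,2''S)-5,5''-dideoxy biflavanone ring E acetate
Product: 14 (2S,2''S)-5,5''-dihydroxy biflavanone ring E acetate (the target as its 4'''-acetate), via bis(trifluoroacetate) 13 (not isolated)
Conditions: Pd(OAc)2 (20 mol %), K2S2O8 (3 equiv), CF3CO2H–(CF3CO)2O 9:1, 40 °C; then ice-water, EtOAc, pH 6 phosphate wash
Reagents that add atoms: trifluoroacetic acid OC(=O)C(F)(F)F
Why: Pd(OAc)2 is converted in the medium into electrophilic Pd(O2CCF3)2, each ketone oxygen binds this divalent palladium and steers concerted metalation–deprotonation to the adjacent C5–H or C5''–H, and the resulting five-membered palladacycle (Pd, O, C4, C4a, C5) is oxidised by persulfate to tetravalent palladium, from which C–O reductive elimination releases the aryl trifluoroacetate. The closest known reaction type is the palladium-catalysed ketone-directed ortho C–H hydroxylation of aryl alkyl ketones, benzo-fused cyclic ketones included, applied here at two sites in one flask. No ring is closed and no stereocentre is formed, so C2 and C2'' only have to survive, which is the reason for the 40 °C ceiling and for stopping the run once the mono-oxygenated stage is consumed. Site selectivity is built into the substrate, since the second ortho position of each carbonyl (C8a, C8a'') carries the pyranone oxygen and the electron-rich C6, C8 and C8'' positions cannot be reached through a five-membered chelate. Chemoselectivity relies on the anhydride, which holds every new phenol as an electron-poor trifluoroacetate and so prevents over-oxidation and dibenzofuran closure onto C2'–H, on the ring E acetate, which damps ring E and the C2'' benzylic position, and on the sparingly soluble persulfate, which keeps the oxidant level low for the anisole ring B. C5'' is flanked by ring B and should react after C5, hence the raised palladium loading.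

Step 9
Reactants: 14 target 4'''-acetate
Product: 15 target CNP0150873.1, the (2S,2''S)-3',6''-linked biflavanone with 5-OH, 7-OMe, 4'-OMe, 5''-OH, 7''-OMe and 4'''-OH
Conditions: HCl (1.25 M in MeOH), CH2Cl2, 25 °C
Reagents that add atoms: none
Why: Acid-catalysed transesterification transfers the acetyl group to methanol; base is avoided because the liberated 4'''-hydroxyflavanone would epimerise at C2'' through its quinone methide and an opened ring F could re-close on the C5'' oxygen (Wessely–Moser rearrangement to the 8''-linked isomer), whereas under mild acid the two chelated 5-hydroxyls keep rings C and F closed.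

**Compound list**

1 | paeonol (2'-hydroxy-4'-methoxyacetophenone) | CC(=O)c1ccc(OC)cc1O | starting material
2 | (E)-3-(dimethylamino)-1-(2-hydroxy-4-methoxyphenyl)prop-2-en-1-one | CN(C)/C=C/C(=O)c1ccc(OC)cc1O | intermediate
3 | 7-methoxy-4H-chromen-4-one | COc1ccc2c(=O)ccoc2c1 | intermediate
4 | (3-bromo-4-methoxyphenyl)boronic acid | COc1ccc(B(O)O)cc1Br | starting material
5 | (2S)-2-(3-bromo-4-methoxyphenyl)-7-methoxychroman-4-one | COc1ccc2c(c1)O[C@H](c1ccc(OC)c(Br)c1)CC2=O | intermediate
6 | 1-(5-bromo-2-hydroxy-4-methoxyphenyl)ethanone | CC(=O)c1cc(Br)c(OC)cc1O | intermediate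
7 | (E)-1-(5-bromo-2-hydroxy-4-methoxyphenyl)-3-(dimethylamino)prop-2-en-1-one | CN(C)/C=C/C(=O)c1cc(Br)c(OC)cc1O | intermediate
8 | 6-bromo-7-methoxy-4H-chromen-4-one | COc1cc2occc(=O)c2cc1Br | intermediate
9 | 7-methoxy-6-(4,4,5,5-tetramethyl-1,3,2-dioxaborolan-2-yl)-4H-chromen-4-one | COc1cc2occc(=O)c2cc1B1OC(C)(C)C(C)(C)O1 | intermediate
10 | (2S)-7-methoxy-2-[4-methoxy-3-(7-methoxy-4-oxo-4H-chromen-6-yl)phenyl]chroman-4-one | COc1ccc2c(c1)O[C@H](c1ccc(OC)c(-c3cc4c(=O)ccoc4cc3OC)c1)CC2=O | intermediate
11 | (4-acetoxyphenyl)boronic acid | CC(=O)Oc1ccc(B(O)O)cc1 | starting material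
12 | (2S,2''S)-5,5''-dideoxy biflavanone, ring E acetate (precursor of the key step) | COc1ccc2c(c1)O[C@H](c1ccc(OC)c(-c3c(OC)cc4c(c3)C(=O)C[C@@H](c3ccc(OC(C)=O)cc3)O4)c1)CC2=O | intermediate
13 | (2S,2''S)-5,5''-bis(trifluoroacetoxy) biflavanone, ring E acetate | COc1cc(OC(=O)C(F)(F)F)c2c(c1)O[C@H](c1ccc(OC)c(-c3c(OC)cc4c(c3OC(=O)C(F)(F)F)C(=O)C[C@@H](c3ccc(OC(C)=O)cc3)O4)c1)CC2=O | intermediate
14 | (2S,2''S)-5,5''-dihydroxy biflavanone, ring E acetate (product of the key step) | COc1cc(O)c2c(c1)O[C@H](c1ccc(OC)c(-c3c(OC)cc4c(c3O)C(=O)C[C@@H](c3ccc(OC(C)=O)cc3)O4)c1)CC2=O | intermediate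
15 | CNP0150873.1, (2S,2''S) | COc1cc(O)c2c(c1)O[C@H](c1ccc(OC)c(-c3c(OC)cc4c(c3O)C(=O)C[C@@H](c3ccc(O)cc3)O4)c1)CC2=O | target

**Step count.** Total steps: 9. Longest linear sequence: 7 (steps 3, 4, 5, 6, 7, 8 and 9 from paeonol); steps 1 and 2 form the side branch.

**Steps most likely to fail**

**Step 8.**
- What may go wrong: palladation may stall at C5'' next to ring B. One-electron oxidation of the anisole ring B, or palladium-mediated dehydrogenation of rings C and F, may outrun C–H oxygenation. Long contact with the acid may erode C2.
- Fallback: a neutral, non-oxidising C–H borylation, known for aryl ketones, followed by oxidation. Setting out from 12, [Ir(OMe)(cod)]2, AsPh3 and B2pin2 in hot octane–dioxane should give, by ketone-directed ortho C–H borylation, the 5,5''-bis(pinacolboronate) F1. Brief oxidation with KHSO5 (Oxone) in aqueous acetone at 0 °C then turns both C–B bonds into C–OH and rejoins the route at 14.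

**Step 6.**
- What may go wrong: base-induced enolisation and retro-oxa-Michael opening of ring C may erode C2. Hydroxide may also open the chromone partner.
- Fallback: temporary removal of the carbonyl that makes the opening possible. Setting out from 5, NaBH4 in MeOH–THF at 0 °C should give the cis alcohol (2S,4S)-2-(3-bromo-4-methoxyphenyl)-7-methoxychroman-4-ol F2, which has no acidic C3–H and cannot ring-open. This is coupled with 9 under ordinary Suzuki–Miyaura conditions (Pd(dppf)Cl2, K2CO3, dioxane–H2O, 80 °C) to the biaryl alcohol F3. Dess–Martin periodinane in CH2Cl2 restores the C4 ketone and returns to 10.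

**Step 7.**
- What may go wrong: hydrolytic loss of the acetate in the aqueous two-phase medium, together with slow aryl transfer to the large chromone, may stall the addition. It may also expose a free 4'''-phenol that epimerises.
- Fallback: a robust ether that is exchanged for the acetate without base. Setting out from 10, the 1,4-addition is run with (4-benzyloxyphenyl)boronic acid to give the ring E benzyl ether F4. Hydrogenolysis (H2, Pd/C, EtOAc, 20 °C) gives the ring E free phenol F5. Ac2O with Sc(OTf)3 (1 mol %) in MeCN at 0 °C then acetylates under Lewis acid catalysis and returns to 12.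

**Further compounds**

F1 | step 8 | (2S,2''S)-5,5''-bis(4,4,5,5-tetramethyl-1,3,2-dioxaborolan-2-yl) derivative of 12 | COc1cc(B5OC(C)(C)C(C)(C)O5)c2c(c1)O[C@H](c1ccc(OC)c(-c3c(OC)cc4c(c3B5OC(C)(C)C(C)(C)O5)C(=O)C[C@@H](c3ccc(OC(C)=O)cc3)O4)c1)CC2=O
F2 | step 6 | (2S,4S)-2-(3-bromo-4-methoxyphenyl)-7-methoxychroman-4-ol | COc1ccc2c(c1)O[C@H](c1ccc(OC)c(Br)c1)C[C@@H]2O
F3 | step 6 | 6-{5-[(2S,4S)-4-hydroxy-7-methoxychroman-2-yl]-2-methoxyphenyl}-7-methoxy-4H-chromen-4-one | COc1ccc2c(c1)O[C@H](c1ccc(OC)c(-c3cc4c(=O)ccoc4cc3OC)c1)C[C@@H]2O
F4 | step 7 | (2S,2''S)-5,5''-dideoxy biflavanone, ring E benzyl ether | COc1ccc2c(c1)O[C@H](c1ccc(OC)c(-c3c(OC)cc4c(c3)C(=O)C[C@@H](c3ccc(OCc5ccccc5)cc3)O4)c1)CC2=O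
F5 | step 7 | (2S,2''S)-5,5''-dideoxy biflavanone, ring E free phenol | COc1ccc2c(c1)O[C@H](c1ccc(OC)c(-c3c(OC)cc4c(c3)C(=O)C[C@@H](c3ccc(O)cc3)O4)c1)CC2=O
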